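Ring A (C1–C5, C10; labdane numbering) is closed last, at C2–C3, exploiting the 1,5-relationship between the C1 oxygen and the C19 ester carbonyl: C2 is the α-carbon of a C1 methyl ketone and C3 the β-carbon of a C4 acrylate. The precursor is a fully elaborated ring B cyclohexane carrying trans C10-acetyl and C5-(methoxycarbonyl)vinyl arms. One operation, a 6-endo Michael ring closure followed by in-flask C-methylation of the resulting C4 ester enolate, forms the trans-decalin and sets the C4 quaternary centre anti to the axial C10 methyl. Ring B is built from 2-methylcyclohexenone by CBS reduction, Claisen chirality transfer and cuprate addition–alkylation.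

Key step: step 10

Remark: labdane numbering is used for all intermediates (ring A C1–C5, C10; ring B C5–C10; side chain C11–C16; C17 exocyclic methylene; C18/C19 the C4 methyl and ester carbon; C20 the C10 methyl); compounds 1 and 6 are assumed to be commercial.

Step 1
Reactants: 1 2-methylcyclohex-2-en-1-one
Product: 2 (1R)-2-methylcyclohex-2-en-1-ol
Conditions: (S)-2-methyl-CBS-oxazaborolidine (10 mol %), catecholborane (1.5 equiv), toluene, −78 °C; aq. NaOH work-up
Reagents that add atoms: none
Why: Corey–Bakshi–Shibata 1,2-reduction in which the α-methylvinyl arm acts as the large group, so the (S)-catalyst should give the (R)-carbinol that later supplies the C5 configuration.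

Step 2
Reactants: 2 (1R)-2-methylcyclohex-2-en-1-ol
Product: 4 methyl 2-[(1R)-2-methylcyclohex-2-en-1-yl]acetate, via ketene acetal 3 (not isolated)
Conditions: MeC(OMe)3 (5 equiv), EtCO2H (cat.), 135 °C, MeOH distilled off
Reagents that add atoms: trimethyl orthoacetate, CC(OC)(OC)OC
Why: Johnson–Claisen rearrangement, whose suprafacial [3,3] shift forms the C5–C4 bond on the ring face that carried the C–O bond, transferring the carbinol chirality to C5 and leaving the C9=C10 olefin.

Step 3
Reactants: 4 methyl 2-[(1R)-2-methylcyclohex-2-en-1-yl]acetate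
Product: 5 methyl 2-[(1R)-2-methyl-4-oxocyclohex-2-en-1-yl]acetate
Conditions: Rh2(cap)4 (dirhodium tetracaprolactamate, 1 mol %), t-BuOOH (70% aq., 5 equiv), K2CO3 (0.5 equiv), CH2Cl2, rt
Reagents that add atoms: tert-butyl hydroperoxide, CC(C)(C)OO
Why: Radical allylic C–H oxidation, which, as in the 7-oxidation of Δ5-steroids, should attack the methylene next to the CH end of the trisubstituted olefin (C8) and give the conjugated enone with C5 untouched.

Step 4
Reactants: 6 (2E)-3-methylpent-2-en-4-yn-1-ol
Product: 7 (2E)-3-methylpenta-2,4-dien-1-ol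
Conditions: H2 (1 atm, 1 equiv uptake), Pd/CaCO3 poisoned with Pb(OAc)2 (Lindlar catalyst), quinoline, EtOAc, 0 °C
Reagents that add atoms: none
Why: Lindlar semihydrogenation should reduce only the terminal alkyne to the vinyl group and leave the (E)-trisubstituted olefin unchanged.

Step 5
Reactants: 7 (2E)-3-methylpenta-2,4-dien-1-ol
Product: 8 (3E)-5-bromo-3-methylpenta-1,3-diene
Conditions: PBr3 (0.4 equiv), pyridine (cat.), Et2O, −20 °C; used at once
Reagents that add atoms: phosphorus tribromide, BrP(Br)Br
Why: SN2 bromination of the primary allylic alcohol through its phosphite ester keeps the (E)-geometry, the conjugated primary bromide also being the thermodynamic allylic isomer.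

Step 6
Reactants: 5 methyl 2-[(1R)-2-methyl-4-oxocyclohex-2-en-1-yl]acetate; 8 (3E)-5-bromo-3-methylpenta-1,3-diene
Product: 11 methyl 2-[(1R,2R,3S)-2-(1-ethoxyethenyl)-2-methyl-3-[(2E)-3-methylpenta-2,4-dien-1-yl]-4-oxocyclohexyl]acetate, via lithium enolate 9 (not isolated), via C9-epimer mixture 10 (not isolated)
Conditions: ethyl vinyl ether, t-BuLi, THF, −78 → 0 °C; CuI (0.5 equiv per Li), −40 °C; 5, −78 → −30 °C; DMPU, 8 (2 equiv), −30 → 0 °C; aq. NH4Cl/NH3; then NaOMe (0.2 equiv), MeOH, rt
Reagents that add atoms: ethyl vinyl ether, C=COCC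
Why: Conjugate addition of the acyl-anion-equivalent cuprate should occur anti to the C5 side chain and create the C10 quaternary centre, the regiodefined C8/C9 enolate is then C-allylated by the primary bromide, and methoxide equilibration of the epimerisable C9 centre should favour the isomer with the dienyl chain equatorial and trans to the ethoxyvinyl group.

Step 7
Reactants: 11 methyl 2-[(1R,2R,3S)-2-(1-ethoxyethenyl)-2-methyl-3-[(2E)-3-methylpenta-2,4-dien-1-yl]-4-oxocyclohexyl]acetate
Product: 12 methyl 2-[(1R,2R,3R)-2-(1-ethoxyethenyl)-2-methyl-4-methylidene-3-[(2E)-3-methylpenta-2,4-dien-1-yl]cyclohexyl]acetate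
Conditions: Ph3PCH3Br (3 equiv), KOtBu (2.8 equiv), THF, 0 °C → rt
Reagents that add atoms: methyltriphenylphosphonium bromide, C[P+](c1ccccc1)(c1ccccc1)c1ccccc1.[Br-]
Why: Wittig methylenation of the ketone, in the presence of the less electrophilic ester and the base-stable enol ether, installs the C8 exocyclic methylene and thereby locks the C9 configuration.

Step 8
Reactants: 12 methyl 2-[(1R,2R,3R)-2-(1-ethoxyethenyl)-2-methyl-4-methylidene-3-[(2E)-3-methylpenta-2,4-dien-1-yl]cyclohexyl]acetate
Product: 15 methyl 2-[(1R,2R,3R)-2-acetyl-2-methyl-4-methylidene-3-[(2E)-3-methylpenta-2,4-dien-1-yl]cyclohexyl]-3-(dimethylamino)propanoate (both C4 epimers), via lithium ester enolate 13 (not isolated), via Mannich base 14 (not isolated)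
Conditions: LDA (LiN(iPr)2, 1.1 equiv), THF, −78 °C; CH2=NMe2+ I− (1.5 equiv), −78 °C → rt; then 1 M aq. HCl–THF, 0 °C, 20 min; NaHCO3
Reagents that add atoms: N,N-dimethylmethyleneiminium iodide (Eschenmoser's salt), C=[N+](C)C.[I-]; water, O
Why: With C8 methylenated and C1 masked as the enol ether the ester α-CH2 is the only acidic site, its enolate undergoes a Mannich reaction with Eschenmoser's salt, and the brief acidic work-up should hydrolyse the enol ether to the C1 methyl ketone much faster than it affects the olefins.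

Step 9
Reactants: 15 methyl 2-[(1R,2R,3R)-2-acetyl-2-methyl-4-methylidene-3-[(2E)-3-methylpenta-2,4-dien-1-yl]cyclohexyl]-3-(dimethylamino)propanoate
Product: 17 methyl 2-[(1S,2S,3R)-2-acetyl-2-methyl-4-methylidene-3-[(2E)-3-methylpenta-2,4-dien-1-yl]cyclohexyl]prop-2-enoate, via ammonium iodide 16 (not isolated)
Conditions: MeI (5 equiv), MeOH, rt; evaporate; sat. aq. NaHCO3–CH2Cl2, rt
Reagents that add atoms: none
Why: N-quaternisation followed by Hofmann-type E1cB loss of trimethylamine gives the α-substituted acrylate, and bicarbonate is too weak to enolise the methyl ketone, so donor and acceptor are unveiled without premature cyclisation.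

Step 10
Reactants: 17 methyl 2-[(1S,2S,3R)-2-acetyl-2-methyl-4-methylidene-3-[(2E)-3-methylpenta-2,4-dien-1-yl]cyclohexyl]prop-2-enoate
Product: 22 methyl (1R,4aS,5R,8aS)-1,4a-dimethyl-6-methylidene-5-[(2E)-3-methylpenta-2,4-dien-1-yl]-4-oxodecahydronaphthalene-1-carboxylate, via ketone enolate 18 (not isolated), via ester enolate 19 (not isolated), via bis-enolate 20 (not isolated), via methylated ketone enolate 21 (not isolated)
Conditions: LiTMP (lithium 2,2,6,6-tetramethylpiperidide, from the amine and n-BuLi; 1.05 equiv), THF, −78 → −30 °C; recool to −78 °C, LiTMP (1.1 equiv); MeI (1.1 equiv), −78 °C, 1 h; aq. NH4Cl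
Reagents that add atoms: iodomethane, CI
Why: The kinetic lithium enolate of the C1 methyl ketone (C2 as nucleophile) adds to the terminal carbon C3 of the C4 acrylate in an intramolecular Michael addition, the closest known reaction type being a Michael-initiated ring closure with enolate trapping (tandem Michael–alkylation). Ring A closes in the 6-endo-trig mode through a chair-like array of the 1,5-diene C2=C1–C10–C5–C4=C3, and because the acetyl and acrylate arms are trans-diequatorial on ring B the ring fusion can only be trans. The one new stereocentre, C4, is set in the methylation: MeI should attack the exocyclic ester enolate on the face opposite the axial C10 methyl, placing the new methyl equatorial and the ester axial. The step needs chemoselectivity between conjugate addition and Claisen acylation at the ester carbonyl, and site selectivity between the two enolates in the alkylation; the unhindered acrylate CH2 should react far faster than a methyl ester carbonyl below −30 °C, and the second equivalent of amide converts whichever enolate is present after ring closure into the bis-enolate, whose more basic ester enolate should be methylated at −78 °C while the ketone enolate stays inert until reprotonation at work-up. The hindered, non-nucleophilic LiTMP is chosen so that amide addition to the acrylate does not compete with deprotonation.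

Step 11
Reactants: 22 methyl (1R,4aS,5R,8aS)-1,4a-dimethyl-6-methylidene-5-[(2E)-3-methylpenta-2,4-dien-1-yl]-4-oxodecahydronaphthalene-1-carboxylate
Product: 23 methyl (1R,4S,4aS,5R,8aS)-4-hydroxy-1,4a-dimethyl-6-methylidene-5-[(2E)-3-methylpenta-2,4-dien-1-yl]decahydronaphthalene-1-carboxylate
Conditions: NaBH4 (2 equiv), MeOH, 0 °C
Reagents that add atoms: none
Why: Borohydride reduction in which the small hydride should attack the C1 ketone axially, from the face opposite the axial C10 methyl (the equatorial path is screened by that methyl and by C11), to give the equatorial alcohol cis to C20 while the hindered axial ester is untouched.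

Step 12
Reactants: 23 methyl (1R,4S,4aS,5R,8aS)-4-hydroxy-1,4a-dimethyl-6-methylidene-5-[(2E)-3-methylpenta-2,4-dien-1-yl]decahydronaphthalene-1-carboxylate
Product: 24 methyl (1R,4S,4aS,5R,8aS)-4-acetoxy-1,4a-dimethyl-6-methylidene-5-[(2E)-3-methylpenta-2,4-dien-1-yl]decahydronaphthalene-1-carboxylate (CNP0235031.1)
Conditions: Ac2O (3 equiv), DMAP (0.2 equiv), pyridine, CH2Cl2, rt
Reagents that add atoms: acetic anhydride, CC(=O)OC(C)=O
Why: DMAP-catalysed O-acetylation of the secondary alcohol proceeds with retention at C1 and completes the target.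

Compound list
1 | 2-methylcyclohex-2-en-1-one | CC1=CCCCC1=O | starting material
2 | (1R)-2-methylcyclohex-2-en-1-ol | CC1=CCCC[C@H]1O | intermediate
3 | 1-methoxy-1-{[(1R)-2-methylcyclohex-2-en-1-yl]oxy}ethene (mixed ketene acetal) | C=C(OC)O[C@@H]1CCCC=C1C | intermediate (not isolated)
4 | methyl 2-[(1R)-2-methylcyclohex-2-en-1-yl]acetate | CC1=CCCC[C@@H]1CC(=O)OC | intermediate
5 | methyl 2-[(1R)-2-methyl-4-oxocyclohex-2-en-1-yl]acetate | CC1=CC(=O)CC[C@@H]1CC(=O)OC | intermediate
6 | (2E)-3-methylpent-2-en-4-yn-1-ol | C#C/C(C)=C/CO | starting material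
7 | (2E)-3-methylpenta-2,4-dien-1-ol | C=C/C(C)=C/CO | intermediate
8 | (3E)-5-bromo-3-methylpenta-1,3-diene | C=C/C(C)=C/CBr | intermediate
9 | lithium (3R,4R)-3-(1-ethoxyethenyl)-4-(2-methoxy-2-oxoethyl)-3-methylcyclohex-1-en-1-olate | C=C(OCC)[C@@]1(C)C=C([O-])CC[C@@H]1CC(=O)OC.[Li+] | intermediate (not isolated)
10 | methyl 2-[(1R,2R)-2-(1-ethoxyethenyl)-2-methyl-3-[(2E)-3-methylpenta-2,4-dien-1-yl]-4-oxocyclohexyl]acetate, both C9 epimers | C=C/C(C)=C/CC1C(=O)CC[C@H](CC(=O)OC)[C@@]1(C)C(=C)OCC | intermediate (not isolated)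
11 | methyl 2-[(1R,2R,3S)-2-(1-ethoxyethenyl)-2-methyl-3-[(2E)-3-methylpenta-2,4-dien-1-yl]-4-oxocyclohexyl]acetate | C=C/C(C)=C/C[C@@H]1C(=O)CC[C@H](CC(=O)OC)[C@@]1(C)C(=C)OCC | intermediate
12 | methyl 2-[(1R,2R,3R)-2-(1-ethoxyethenyl)-2-methyl-4-methylidene-3-[(2E)-3-methylpenta-2,4-dien-1-yl]cyclohexyl]acetate | C=C/C(C)=C/C[C@@H]1C(=C)CC[C@H](CC(=O)OC)[C@@]1(C)C(=C)OCC | intermediate
13 | lithium enolate of ester 12 (C4=C19 enolate, ring B stereocentres as in 12) | C=C/C(C)=C/C[C@@H]1C(=C)CC[C@H](C=C([O-])OC)[C@@]1(C)C(=C)OCC.[Li+] | intermediate (not isolated)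
14 | methyl 3-(dimethylamino)-2-[(1R,2R,3R)-2-(1-ethoxyethenyl)-2-methyl-4-methylidene-3-[(2E)-3-methylpenta-2,4-dien-1-yl]cyclohexyl]propanoate, both C4 epimers | C=C/C(C)=C/C[C@@H]1C(=C)CC[C@H](C(CN(C)C)C(=O)OC)[C@@]1(C)C(=C)OCC | intermediate (not isolated)
15 | methyl 2-[(1R,2R,3R)-2-acetyl-2-methyl-4-methylidene-3-[(2E)-3-methylpenta-2,4-dien-1-yl]cyclohexyl]-3-(dimethylamino)propanoate, both C4 epimers | C=C/C(C)=C/C[C@@H]1C(=C)CC[C@H](C(CN(C)C)C(=O)OC)[C@@]1(C)C(C)=O | intermediate
16 | N,N,N-trimethylammonium iodide of 15 (quaternised Mannich base) | C=C/C(C)=C/C[C@@H]1C(=C)CC[C@H](C(C[N+](C)(C)C)C(=O)OC)[C@@]1(C)C(C)=O.[I-] | intermediate (not isolated)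
17 | methyl 2-[(1S,2S,3R)-2-acetyl-2-methyl-4-methylidene-3-[(2E)-3-methylpenta-2,4-dien-1-yl]cyclohexyl]prop-2-enoate | C=C/C(C)=C/C[C@@H]1C(=C)CC[C@H](C(=C)C(=O)OC)[C@@]1(C)C(C)=O | intermediate
18 | lithium enolate of the C1 methyl ketone of 17 (C1(OLi)=C2H2) | C=C/C(C)=C/C[C@@H]1C(=C)CC[C@H](C(=C)C(=O)OC)[C@@]1(C)C([O-])=C.[Li+] | intermediate (not isolated)
19 | ring-closed lithium ester enolate (trans-decalin, C1 ketone, C4=C19 enolate; C5, C9, C10 as in 22) | C=C/C(C)=C/C[C@@H]1C(=C)CC[C@H]2[C@@]1(C)C(=O)CCC2=C([O-])OC.[Li+] | intermediate (not isolated)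
20 | dilithium bis-enolate (C1(OLi)=C2 and C4=C19(OLi)OMe; C5, C9, C10 as in 22) | C=C/C(C)=C/C[C@@H]1C(=C)CC[C@H]2[C@@]1(C)C([O-])=CCC2=C([O-])OC.[Li+].[Li+] | intermediate (not isolated)
21 | lithium C1(OLi)=C2 enolate of 22 | C=C/C(C)=C/C[C@@H]1C(=C)CC[C@H]2[C@@]1(C)C([O-])=CC[C@@]2(C)C(=O)OC.[Li+] | intermediate (not isolated)
22 | methyl (1R,4aS,5R,8aS)-1,4a-dimethyl-6-methylidene-5-[(2E)-3-methylpenta-2,4-dien-1-yl]-4-oxodecahydronaphthalene-1-carboxylate | C=C/C(C)=C/C[C@@H]1C(=C)CC[C@H]2[C@@]1(C)C(=O)CC[C@@]2(C)C(=O)OC | intermediate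
23 | methyl (1R,4S,4aS,5R,8aS)-4-hydroxy-1,4a-dimethyl-6-methylidene-5-[(2E)-3-methylpenta-2,4-dien-1-yl]decahydronaphthalene-1-carboxylate | C=C/C(C)=C/C[C@@H]1C(=C)CC[C@H]2[C@@]1(C)[C@@H](O)CC[C@@]2(C)C(=O)OC | intermediate
24 | methyl (1R,4S,4aS,5R,8aS)-4-acetoxy-1,4a-dimethyl-6-methylidene-5-[(2E)-3-methylpenta-2,4-dien-1-yl]decahydronaphthalene-1-carboxylate | C=C/C(C)=C/C[C@@H]1C(=C)CC[C@H]2[C@@]1(C)[C@@H](OC(C)=O)CC[C@@]2(C)C(=O)OC | target

Total step count: 12. Longest linear sequence: 10 steps (steps 1–3 and 6–12); steps 4–5 form the two-step side-chain branch.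

Steps most likely to fail

Step 10. The ester enolate formed on ring closure may pass its charge to C2 by proton transfer, so that methylation ends up at C2 or does not occur; the ketone enolate may also acylate on the ester carbonyl instead of adding to C3. The fallback separates ring closure from quaternisation of C4, setting out from 17 and returning at 23. Compound 17 is cyclised alone with KOtBu (0.2 equiv) in t-BuOH–THF at 0 °C to the Michael adduct methyl (4aR,5R,8aR)-4a-methyl-6-methylidene-5-[(2E)-3-methylpenta-2,4-dien-1-yl]-4-oxodecahydronaphthalene-1-carboxylate F1 (C4 epimers). NaBH4 in MeOH then reduces C1 axially to methyl (4S,4aR,5R,8aR)-4-hydroxy-4a-methyl-6-methylidene-5-[(2E)-3-methylpenta-2,4-dien-1-yl]decahydronaphthalene-1-carboxylate F2. With no enolisable ketone left, the alkoxide–ester-enolate dianion of F2 (LDA, 2.2 equiv, THF, −78 → −20 °C) is C-methylated by MeI anti to the C10 methyl (Fráter–Seebach-type dianion alkylation), which should give 23.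

Step 6. 1,4-Addition to the β,β-disubstituted enone may be slow enough for 1,2-addition or enone recovery to take over, and the copper-containing enolate may exchange protons before it is allylated, scrambling regiochemistry. The fallback splits the two events, setting out from 5 and returning at 11. The same cuprate with Me3SiCl (3 equiv) at −78 °C, which accelerates the addition and traps the enolate, should give methyl 2-[(1R,2R)-2-(1-ethoxyethenyl)-2-methyl-4-(trimethylsilyloxy)cyclohex-3-en-1-yl]acetate F3, which is isolated. MeLi (THF, 0 °C) then releases the copper-free lithium enolate 9 regiospecifically; allylation with 8 in THF–DMPU and the same methoxide equilibration lead to 11.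

Step 7. The basic ylide may simply enolise the hindered C8 ketone, giving recovered ketone and loss of C9 integrity rather than olefination. The fallback is a Peterson olefination, setting out from 11 and returning at 12. Me3SiCH2Li premixed with CeCl3 (THF, −78 °C) adds to the ketone without enolisation or ester attack to give methyl 2-[(1R,2R,3S)-2-(1-ethoxyethenyl)-4-hydroxy-2-methyl-3-[(2E)-3-methylpenta-2,4-dien-1-yl]-4-[(trimethylsilyl)methyl]cyclohexyl]acetate F4 (C8 epimers), and KH (THF, 0 °C) effects syn-elimination to 12.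

Further compounds
F1 | step 10 | methyl (4aR,5R,8aR)-4a-methyl-6-methylidene-5-[(2E)-3-methylpenta-2,4-dien-1-yl]-4-oxodecahydronaphthalene-1-carboxylate (C4 epimers) | C=C/C(C)=C/C[C@@H]1C(=C)CC[C@H]2[C@@]1(C)C(=O)CCC2C(=O)OC
F2 | step 10 | methyl (4S,4aR,5R,8aR)-4-hydroxy-4a-methyl-6-methylidene-5-[(2E)-3-methylpenta-2,4-dien-1-yl]decahydronaphthalene-1-carboxylate (C4 epimers) | C=C/C(C)=C/C[C@@H]1C(=C)CC[C@H]2[C@@]1(C)[C@@H](O)CCC2C(=O)OC
F3 | step 6 | methyl 2-[(1R,2R)-2-(1-ethoxyethenyl)-2-methyl-4-(trimethylsilyloxy)cyclohex-3-en-1-yl]acetate | C=C(OCC)[C@@]1(C)C=C(O[Si](C)(C)C)CC[C@@H]1CC(=O)OC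
F4 | step 7 | methyl 2-[(1R,2R,3S)-2-(1-ethoxyethenyl)-4-hydroxy-2-methyl-3-[(2E)-3-methylpenta-2,4-dien-1-yl]-4-[(trimethylsilyl)methyl]cyclohexyl]acetate (C8 epimers) | C=C/C(C)=C/C[C@@H]1C(O)(C[Si](C)(C)C)CC[C@H](CC(=O)OC)[C@@]1(C)C(=C)OCC
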